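**Plan**
Retrosynthetic cuts, in order: (1) the exocyclic bond between the side-chain ketone carbon and C3 of the 4-hydroxy-5,6-dihydro-2H-pyran-2-one ring; (2) the C(=CH2)–CH2 bond of the skipped diene (terminal alkyne plus allyl group); (3) the Cα–allyl bond of the β-hydroxy acid; (4) the carbinol C–H bond (β-keto ester).
Forward: the chain is grown from (S)-2-methylbutanoic acid (β-keto ester, hydrogenation, anti-allylation), its hydroxy acid is locked in a 1,3-dioxan-4-one helper ring, and a ruthenium ene coupling with pent-4-ynoic acid installs the diene. The lactone ring is made separately by dearomatising hydrogenation of triacetic acid lactone; the two are then united and the helper ring removed.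
Enabling feature: ring C3 lies between the lactone carbonyl C2 and the enolised C4–OH, so an acyl group first placed on the C4 oxygen migrates to C3 and stays there as the chelated, acidic tricarbonyl enol.
Stereochemistry: sec-butyl centre bought with (S)-2-methylbutanoic acid; carbinol centre from (R)-BINAP/ruthenium hydrogenation; α-centre from dianion alkylation anti to the carbinol substituent; E-alkene from the ene coupling; ring C6 from catalyst-controlled pyrone hydrogenation.

Key step: step 8

Assumption: the (S)-configured biaryl diphosphine is taken to be the enantiomer that hydrogenates the pyrone to the (6R)-lactone (the (R)-ligand is used if the sense is the reverse), and the acylated lactones are written as their 4-hydroxy enol tautomers.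

**Route**

Step 1
Reactants: 1 (2S)-2-methylbutanoic acid
Product: 3 methyl (4S)-4-methyl-3-oxohexanoate, via acyl imidazolide 2 (not isolated)
Conditions: CDI (1.1 equiv), THF, 23 °C; then methyl potassium malonate (1.5 equiv), MgCl2 (1.5 equiv), THF, 23 → 40 °C; aq HCl work-up
Reagents that add atoms: methyl potassium malonate, COC(=O)CC(=O)[O-].[K+]
Why: Masamune-type two-carbon homologation, in which the acyl imidazolide is C-acylated by the magnesium-chelated malonate half ester and decarboxylates on work-up under conditions mild enough that the existing α-stereocentre (it becomes C4) should not epimerise; no new stereocentre is formed.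

Step 2
Reactants: 3 methyl (4S)-4-methyl-3-oxohexanoate
Product: 4 methyl (3S,4S)-3-hydroxy-4-methylhexanoate
Conditions: RuCl2[(R)-BINAP] (0.5 mol %), H2 (50 bar), MeOH, 50 °C
Reagents that add atoms: none
Why: Noyori asymmetric hydrogenation of a β-keto ester, in which the ester-chelated ruthenium hydride of the (R)-ligand should deliver hydrogen to one ketone face under catalyst control (the spatial sense that gives (R)-3-hydroxybutanoate, named 3S here because the sec-butyl branch outranks the CH2CO2Me arm), overriding the weak bias of the neighbouring C4 centre.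

Step 3
Reactants: 4 methyl (3S,4S)-3-hydroxy-4-methylhexanoate
Product: 5 methyl (2R,3R,4S)-3-hydroxy-4-methyl-2-(prop-2-en-1-yl)hexanoate
Conditions: LDA (2.2 equiv), THF, −78 → −20 °C; allyl bromide (1.5 equiv), DMPU, −78 → −10 °C; aq NH4Cl
Reagents that add atoms: allyl bromide, C=CCBr
Why: Fráter–Seebach alkylation, in which the lithium-chelated alkoxide/enolate dianion should be allylated on the face opposite the C3 sec-butyl substituent, setting C2 anti to the hydroxyl (2R).

Step 4
Reactants: 5 methyl (2R,3R,4S)-3-hydroxy-4-methyl-2-(prop-2-en-1-yl)hexanoate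
Product: 6 (2R,3R,4S)-3-hydroxy-4-methyl-2-(prop-2-en-1-yl)hexanoic acid
Conditions: LiOH·H2O (3 equiv), THF/MeOH/H2O, 0 → 23 °C; then 1 M HCl to pH 3
Reagents that add atoms: lithium hydroxide, [Li+].[OH-]
Why: Ester saponification carried out while the substrate is still a plain α-alkyl β-hydroxy ester (no β,γ-unsaturation yet), so acyl attack by hydroxide should outrun retro-aldol cleavage and C2 epimerisation; no stereocentre is touched.

Step 5
Reactants: 6 (2R,3R,4S)-3-hydroxy-4-methyl-2-(prop-2-en-1-yl)hexanoic acid
Product: 7 (5R,6R)-6-[(2S)-butan-2-yl]-2,2-dimethyl-5-(prop-2-en-1-yl)-1,3-dioxan-4-one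
Conditions: 2-methoxypropene (3 equiv), PPTS (10 mol %), CH2Cl2, 0 → 23 °C
Reagents that add atoms: 2-methoxypropene, C=C(C)OC
Why: Acid-catalysed acetonide formation (ketalisation of the hydroxyl, then displacement of methanol by the carboxyl) should close a six-membered acylal ring with both substituents equatorial, masking the hydroxyl and the hindered carboxyl with a single helper; no stereocentre is touched.

Step 6
Reactants: 7 (5R,6R)-6-[(2S)-butan-2-yl]-2,2-dimethyl-5-(prop-2-en-1-yl)-1,3-dioxan-4-one; 8 pent-4-ynoic acid
Product: 9 (6E)-7-[(5R,6R)-6-[(2S)-butan-2-yl]-2,2-dimethyl-4-oxo-1,3-dioxan-5-yl]-4-methylidenehept-6-enoic acid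
Conditions: [CpRu(MeCN)3]PF6 (10 mol %), acetone, 23 °C
Reagents that add atoms: none
Why: Ruthenium-catalysed Alder-ene type alkene–alkyne coupling, in which oxidative cyclisation joins the substituted alkyne carbon to the terminal alkene carbon in a ruthenacyclopentene, and β-hydride elimination from the allylic CH2 followed by reductive elimination should give the branched 1,1-disubstituted alkene and the E-alkene of the skipped diene with full atom economy, leaving the C5 stereocentre of the dioxanone untouched.

Step 7
Reactants: 10 4-hydroxy-6-methyl-2H-pyran-2-one (triacetic acid lactone)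
Product: 11 (6R)-4-hydroxy-6-methyl-5,6-dihydro-2H-pyran-2-one
Conditions: Ru(OAc)2[(S)-MeO-BIPHEP] (1 mol %), HBF4·OEt2 (2 mol %), H2 (60 bar), MeOH, 60 °C
Reagents that add atoms: none
Why: Dearomatising asymmetric hydrogenation of a 2-pyrone, in which the cationic divalent ruthenium diphosphine catalyst binds the 4-hydroxy/carbonyl array and should saturate only the C5=C6 bond from the face chosen by the ligand (C6 becomes R), the resulting enolised β-keto lactone being reduced further only under more forcing conditions.

Step 8
Reactants: 9 (6E)-7-[(5R,6R)-6-[(2S)-butan-2-yl]-2,2-dimethyl-4-oxo-1,3-dioxan-5-yl]-4-methylidenehept-6-enoic acid; 11 (6R)-4-hydroxy-6-methyl-5,6-dihydro-2H-pyran-2-one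
Product: 13 (6R)-3-[(6E)-7-[(5R,6R)-6-[(2S)-butan-2-yl]-2,2-dimethyl-4-oxo-1,3-dioxan-5-yl]-4-methylidenehept-6-enoyl]-4-hydroxy-6-methyl-5,6-dihydro-2H-pyran-2-one, via enol ester 12 (not isolated)
Conditions: DCC (1.1 equiv), DMAP (1.5 equiv), CH2Cl2, 0 → 23 °C (40 °C if the enol ester persists)
Reagents that add atoms: none
Why: DCC turns the C1 carboxyl of 9 into an O-acylisourea that DMAP relays as an N-acylpyridinium ion, the C4 enol oxygen of 11 is acylated to enol ester 12, and DMAP then reopens this vinylogous mixed anhydride to an acylpyridinium/lactone-enolate ion pair that recombines at C3, the carbon flanked by the lactone carbonyl C2 and the C4 oxygen. The closest known reaction type is the Steglich-type O-acylation of a cyclic 1,3-dicarbonyl compound followed by DMAP-mediated Fries-type 1,3 O-to-C acyl migration, the standard entry to 3-acyl-4-hydroxypyranones, 3-acyltetronic acids and 3-acyltetramic acids. No ring is closed and no stereocentre is formed; C6 of the lactone, C5 and C6 of the dioxanone and the sec-butyl centre are spectators. The step needs C- over O-acylation, which is secured thermodynamically because the product is deprotonated to a hydrogen-bond-stabilised tricarbonyl enolate and is thereby withdrawn from the acyl-transfer equilibrium. It also needs activation of one carboxyl only and no acylation of the hydroxyl, which the dioxanone ring secures by locking both competing groups. The mild amine base and a temperature at or below 40 °C should leave the allylic C5–H of the dioxanone and the skipped diene unmoved.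

Step 9
Reactants: 13 (6R)-3-[(6E)-7-[(5R,6R)-6-[(2S)-butan-2-yl]-2,2-dimethyl-4-oxo-1,3-dioxan-5-yl]-4-methylidenehept-6-enoyl]-4-hydroxy-6-methyl-5,6-dihydro-2H-pyran-2-one
Product: 14 (2R,3E)-2-[(1R,2S)-1-hydroxy-2-methylbutyl]-9-[(6R)-4-hydroxy-6-methyl-2-oxo-5,6-dihydro-2H-pyran-3-yl]-6-methylidene-9-oxonon-3-enoic acid (target)
Conditions: 1 M aq HCl/THF (1:3), 23 °C
Reagents that add atoms: none
Why: Acid-catalysed acylal hydrolysis (alkyl–oxygen cleavage through an oxocarbenium ion, the oxygen of water leaving in acetone) should free hydroxyl and carboxyl together under conditions too mild to shift the skipped diene, open the δ-lactone or epimerise the allylic α-centre; all stereocentres are carried over unchanged.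

**Compound list**
1 | (2S)-2-methylbutanoic acid | CC[C@H](C)C(=O)O | starting material
2 | (2S)-1-(1H-imidazol-1-yl)-2-methylbutan-1-one (acyl imidazolide) | CC[C@H](C)C(=O)n1ccnc1 | intermediate
3 | methyl (4S)-4-methyl-3-oxohexanoate | CC[C@H](C)C(=O)CC(=O)OC | intermediate
4 | methyl (3S,4S)-3-hydroxy-4-methylhexanoate | CC[C@H](C)[C@@H](O)CC(=O)OC | intermediate
5 | methyl (2R,3R,4S)-3-hydroxy-4-methyl-2-(prop-2-en-1-yl)hexanoate | C=CC[C@@H](C(=O)OC)[C@H](O)[C@@H](C)CC | intermediate
6 | (2R,3R,4S)-3-hydroxy-4-methyl-2-(prop-2-en-1-yl)hexanoic acid | C=CC[C@@H](C(=O)O)[C@H](O)[C@@H](C)CC | intermediate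
7 | (5R,6R)-6-[(2S)-butan-2-yl]-2,2-dimethyl-5-(prop-2-en-1-yl)-1,3-dioxan-4-one | C=CC[C@H]1C(=O)OC(C)(C)O[C@@H]1[C@@H](C)CC | intermediate
8 | pent-4-ynoic acid | C#CCCC(=O)O | starting material
9 | (6E)-7-[(5R,6R)-6-[(2S)-butan-2-yl]-2,2-dimethyl-4-oxo-1,3-dioxan-5-yl]-4-methylidenehept-6-enoic acid | C=C(C/C=C/[C@H]1C(=O)OC(C)(C)O[C@@H]1[C@@H](C)CC)CCC(=O)O | intermediate
10 | 4-hydroxy-6-methyl-2H-pyran-2-one (triacetic acid lactone) | CC1=CC(O)=CC(=O)O1 | starting material
11 | (6R)-4-hydroxy-6-methyl-5,6-dihydro-2H-pyran-2-one (enol form of (6R)-6-methyloxane-2,4-dione) | C[C@@H]1CC(O)=CC(=O)O1 | intermediate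
12 | (6R)-6-methyl-2-oxo-5,6-dihydro-2H-pyran-4-yl (6E)-7-[(5R,6R)-6-[(2S)-butan-2-yl]-2,2-dimethyl-4-oxo-1,3-dioxan-5-yl]-4-methylidenehept-6-enoate (enol ester) | C=C(C/C=C/[C@H]1C(=O)OC(C)(C)O[C@@H]1[C@@H](C)CC)CCC(=O)OC2=CC(=O)O[C@H](C)C2 | intermediate
13 | (6R)-3-[(6E)-7-[(5R,6R)-6-[(2S)-butan-2-yl]-2,2-dimethyl-4-oxo-1,3-dioxan-5-yl]-4-methylidenehept-6-enoyl]-4-hydroxy-6-methyl-5,6-dihydro-2H-pyran-2-one | C=C(C/C=C/[C@H]1C(=O)OC(C)(C)O[C@@H]1[C@@H](C)CC)CCC(=O)C2=C(O)C[C@@H](C)OC2=O | intermediate
14 | (2R,3E)-2-[(1R,2S)-1-hydroxy-2-methylbutyl]-9-[(6R)-4-hydroxy-6-methyl-2-oxo-5,6-dihydro-2H-pyran-3-yl]-6-methylidene-9-oxonon-3-enoic acid | C=C(C/C=C/[C@@H](C(=O)O)[C@H](O)[C@@H](C)CC)CCC(=O)C1=C(O)C[C@@H](C)OC1=O | target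

**Step count and risks**
Total steps: 9. Longest linear sequence: 8 steps (steps 1–6, 8 and 9, from 1 to 14); step 7 supplies the lactone fragment in one step.

Steps most likely to fail:

Step 6. The free carboxylic acid of 8 may bind the cationic ruthenium centre, or add across its own activated alkyne to give an enol lactone, faster than the ene coupling proceeds. The fallback sets out from 7 and carries the acyl group through the ruthenium step already activated and non-acidic. Coupling of 7 with commercial 2,5-dioxopyrrolidin-1-yl pent-4-ynoate under the same catalyst should give the active ester 2,5-dioxopyrrolidin-1-yl (6E)-7-[(5R,6R)-6-[(2S)-butan-2-yl]-2,2-dimethyl-4-oxo-1,3-dioxan-5-yl]-4-methylidenehept-6-enoate F1. F1 is then united with 11 by Et3N/DMAP in CH2Cl2 (O-acylation by the preformed active ester, then the same 1,3-acyl shift), so neither a free acid nor a carbodiimide is needed. This path bypasses 9 and comes back to the route at 13.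

Step 8. The acyl transfer may stall at the enol ester, the O-acylisourea may rearrange to an unreactive N-acylurea, or prolonged contact with DMAP may open the dioxanone or epimerise its C5. The fallback reverses the order of union and sets out from 11 and 8. The same carbodiimide/DMAP C-acylation with the simple, robust acid should give (6R)-4-hydroxy-6-methyl-3-(pent-4-ynoyl)-5,6-dihydro-2H-pyran-2-one F2. The [CpRu(MeCN)3]PF6 ene coupling of F2 with 7 in acetone then builds the skipped diene last, under neutral conditions, and comes back to the route at 13.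

Step 7. Facial discrimination on the flat pyrone may be poor, or reduction may run on to the saturated 4-hydroxy lactone. The fallback buys the stereocentre and sets out from commercial ethyl (3R)-3-hydroxybutanoate in place of 10. Claisen condensation with the lithium enolate of tert-butyl acetate (LDA, THF, −78 → −20 °C, excess enolate to cover the free hydroxyl) should give tert-butyl (5R)-5-hydroxy-3-oxohexanoate F3. CF3CO2H in CH2Cl2 then cleaves the tert-butyl ester and closes the lactone, and the path comes back to the route at 11.

Further compounds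
F1 | step 6 | 2,5-dioxopyrrolidin-1-yl (6E)-7-[(5R,6R)-6-[(2S)-butan-2-yl]-2,2-dimethyl-4-oxo-1,3-dioxan-5-yl]-4-methylidenehept-6-enoate | C=C(C/C=C/[C@H]1C(=O)OC(C)(C)O[C@@H]1[C@@H](C)CC)CCC(=O)ON2C(=O)CCC2=O
F2 | step 8 | (6R)-4-hydroxy-6-methyl-3-(pent-4-ynoyl)-5,6-dihydro-2H-pyran-2-one | C#CCCC(=O)C1=C(O)C[C@@H](C)OC1=O
F3 | step 7 | tert-butyl (5R)-5-hydroxy-3-oxohexanoate | C[C@@H](O)CC(=O)CC(=O)OC(C)(C)C
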